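**Analysis of the target**

Sarmentosumin C is a (2S)-flavanone of the pinocembrin type: ring A is a phloroglucinol, ring C a dihydropyranone and ring B an unsubstituted phenyl on C2. Ring A is fully substituted: C8 carries a 2-hydroxybenzyl group (ring H) and C6 a chain of four 2-hydroxybenzyl units (rings D to G, counted outward from ring A), in which each methylene joins the carbon para to the hydroxyl of one ring to the carbon ortho to the hydroxyl of the next. C2 is the only stereocentre; it is benzylic, bears the ring C ether oxygen and lies β to the C4 carbonyl, so base or strong acid can open ring C to the achiral chalcone and erase it. Seven phenols and five diarylmethane methylenes make the free compound prone to oxidation and quinone-methide chemistry, so the phenols should stay masked until the end of the route. The real difficulty is ring A: C6 and C8 sit in almost identical environments yet bear different benzyl groups, and the three oxygens have different fates (the C8a oxygen becomes O1 of ring C, the C5 hydroxyl is chelated to the C4 carbonyl, the C7 hydroxyl is free), so electrophilic benzylation of a phloroglucinol cannot tell the positions apart. The chain is repetitive and can be grown by repeated use of one bifunctional ring. The strategy rests on the fact that the bonds C8a–C8, C7–C6 and C8a–C4a of ring A can be made from two acyclic partners, each already carrying one of the two benzyl groups, so that the placement of both benzyls and the differentiation of the oxygens on C5, C7 and C8a follow from connectivity and not from selectivity.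

**Retrosynthetic reasoning**

Target 34 is traced back to 33 and then to 32 by cutting only oxygen–protecting-group bonds. The five benzyl ethers and the C5 ethyl ether of 33 are meant to fall in one Lewis-acid dealkylation; the ethyl group lies peri to the C4 carbonyl and is therefore activated by chelation. The silyl ether of 32 is removed one step earlier under buffered conditions, so that no phenoxide is generated next to the base-sensitive ring C.

Ring C of 32 is opened at C4–C4a, which leads to acid 30 (activated in the flask as 31). C4a is the only unsubstituted carbon of ring A and is flanked by two oxygens and para to the third, so an intramolecular acylation has one possible site and forms a six-membered ring. C2 is not part of the bond-forming event and keeps its configuration. Acid 30 comes from ester 29 by a non-basic ester cleavage.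

Ester 29 is cut at O1–C2 into phenol 27 and hydroxy ester 28. 27 has exactly one free hydroxyl, the future O1, and 28 is a chiral-pool (R)-alcohol, so an invertive Mitsunobu displacement should set the (S)-centre. Making this bond before ring closure means the stereocentre arises by substitution and not by a reversible oxa-Michael addition.

Phenol 27 is cut at three ring A bonds (C8a–C8, C7–C6, C8a–C4a) into diazo ketone 19 and siloxyalkyne 23. This is the central disconnection: 19 carries the chain benzyl on its diazo carbon (future C6) and the ethoxy group on its vinyl carbon (future C5), while 23 carries the ring H benzyl (future C8) and the silyloxy group (future C7). The ketene oxygen ends as the free C8a hydroxyl and the vinyl CH2 as the unsubstituted C4a. The forward reaction has to achieve a Wolff rearrangement with vinyl migration, a regioselective ketene–alkyne [2+2] addition and an electrocyclic cascade, passing through 24, 25 and 26.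

Diazo ketone 19 derives from ketone 17 by diazo transfer at its only enolisable position. 17 is cut at the acyl–vinyl bond into Weinreb amide 14 and ethyl vinyl ether 15 (used as its lithio derivative 16). Amide 14 comes from ester 13, and 13 from aryl bromide 12 by sp2–sp3 cross-coupling, so the three-carbon acyl chain is attached only once the four-ring chain is complete.

Bromide 12 is cut at each aryl–CH2 bond on the side of the ring carbon ortho to oxygen. Every cut gives an aryllithium (4, 7 or 10) and the same aldehyde 2, whose bromine becomes the nucleophilic site of the next round. Three rounds of addition and ionic reduction (via 5, 6, 8, 9, 11) start from bromide 3; aldehyde 2 comes from 1 by benzylation. One building block thus supplies rings D, E and F.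

Siloxyalkyne 23 is cut at the alkyne, leading to arylacetate 21 through ynolate 22 (one-carbon homologation with rearrangement and O-silylation); 21 comes from phenol ester 20 by benzylation.

**Alternatives that were turned down**

Alternative 1: The disconnection removes the two terminal phenol rings (ring G at the chain end and ring H on the C8 methylene) at their CH2–aryl bonds. Both rings are traced to cyclohex-2-enone A2, and the two methylene carbons to the formyl groups of the penta-MOM flavone dialdehyde A1. In the forward key step the lithium dienolate of A2 would add through its α′-carbon to both aldehydes of A1; dehydration and base-mediated migration of the exocyclic double bonds into the rings would aromatise both to the free phenols of flavone A3.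
- For it: two rings arise from one cheap C6 unit in a single operation, the aldol/isomerisation chemistry is of a known type, and methoxymethyl groups come off under mild acid. On precedent and on the gentleness of the final deprotection this alternative is the stronger one.
- Against it: the key step is spent on the two least demanding aryl–CH2 bonds, which in the chosen route cost one aryllithium addition and one ionic reduction each. A1 must already contain the hexasubstituted ring A with two different carbon substituents on C6 and C8, so the actual problem is moved into the precursor. The dienolate must also discriminate between two aldehydes and the flavone enone, and A3 is a flavone, so C2 still has to be created by an enantioselective conjugate reduction of a hindered polyphenolic substrate.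
- In its place the chosen strategy offers a ring A whose substitution is fixed by connectivity and a C2 centre taken from the chiral pool.

Alternative 2: The disconnection is O1–C8a. Ring C would be closed by intramolecular C–O coupling of the (S)-configured secondary benzylic alcohol of hepta-MOM bromo carbinol A4 with its C8a bromide (Pd(OAc)2, a bulky di-tert-butylbiarylphosphine and Cs2CO3), giving 4-silyloxyflavan A5.
- For it: the carbinol C–O bond is never broken, so C2 is carried with retention and the elimination and ionisation risks of an invertive displacement do not arise. On the security of the stereocentre this is at least as strong as step 15 of the chosen route.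
- Against it: the bromide of A4 is flanked by the C8 benzyl group and the C4 side chain on a very electron-rich ring, so oxidative addition is slow and crowded. The palladium alkoxide of a secondary benzylic alcohol can lose β-hydride to give the ketone and the reduced arene. C4 must be carried as a protected alcohol (as an epimer mixture) and re-oxidised afterwards. A4 again presupposes a fully differentiated hexasubstituted ring A, now with bromine on C8a and a carbon chain on C4a, which is harder to reach than phenol 27.
- The chosen route concentrates its uncertainty in one new step, but that step delivers ring A with a free C8a hydroxyl and a free C4a position and needs no redox adjustment at C4.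

Alternative 3: The disconnection is C4–C4a with the O1–C2 aryl ether already in place in hepta-benzyl (S)-acid A6. In the forward key step the acid is activated as its trifluoroacetic mixed anhydride and acylates C4a, closing ring C to hepta-O-benzyl flavanone A7.
- For it: the closure is precedented, attacks the only free and most activated position of ring A, leaves C2 untouched, and uniform benzyl protection allows a single final deprotection with no ethyl ether to cleave. On endgame simplicity it is stronger than the chosen sequence, and it is in fact the same ring closure as step 17 below.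
- Against it as a strategy: it begins after the difficulty. A6 needs a phloroglucinol with two different C-benzyl groups on C6 and C8 and with the C8a oxygen distinguished from those on C5 and C7, and the alternative provides no bond-forming logic for that. By classical substitution this means a longer sequence of directed metalations and protecting-group exchanges with a site-selectivity question at each stage.
- The chosen strategy keeps this closure and supplies what is missing: a construction of ring A in which each benzyl arrives on its own fragment. The price is a mixed protection pattern (ethyl, silyl, benzyl) and two extra deprotection operations.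

Key step: step 14

**Remarks before the steps**

- Assumption: 1-(benzyloxy)-2-bromobenzene, methyl 2-(2-hydroxyphenyl)acetate and (3-ethoxy-3-oxopropyl)zinc bromide (THF solution) are taken as commercial. The C5 ethoxy group is treated as a protecting group.
- Abbreviations in names:
  - Ar2 = 2-(benzyloxy)-5-[2-(benzyloxy)benzyl]phenyl (rings F–G).
  - Ar3 = 2-(benzyloxy)-5-{2-(benzyloxy)-5-[2-(benzyloxy)benzyl]benzyl}phenyl (rings E–G).
  - Ar4 = 2-(benzyloxy)-5-{2-(benzyloxy)-5-[2-(benzyloxy)-5-(2-(benzyloxy)benzyl)benzyl]benzyl}phenyl (rings D–G).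

**Route**

Step 1
Reactants: 1 3-bromo-4-hydroxybenzaldehyde
Product: 2 4-(benzyloxy)-3-bromobenzaldehyde
Conditions: BnBr, K2CO3, DMF, rt
Reagents that add atoms: benzyl bromide, BrCc1ccccc1
Why: Williamson etherification of an acidic para-formyl phenol; the aldehyde and the aryl bromide are inert to carbonate.

Step 2
Reactants: 3 1-(benzyloxy)-2-bromobenzene; 2 4-(benzyloxy)-3-bromobenzaldehyde
Product: 5 [2-(benzyloxy)phenyl][4-(benzyloxy)-3-bromophenyl]methanol (racemic), via aryllithium 4 (not isolated)
Conditions: n-BuLi, THF, −78 °C; then 2, −78 °C; H2O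
Reagents that add atoms: none
Why: Bromine–lithium exchange followed by 1,2-addition of the aryllithium to the aldehyde, which at −78 °C should be much faster than exchange with the aryl bromide of 2; the carbinol centre is racemic and is removed in step 3.

Step 3
Reactants: 5 [2-(benzyloxy)phenyl][4-(benzyloxy)-3-bromophenyl]methanol
Product: 6 1-(benzyloxy)-2-bromo-4-[2-(benzyloxy)benzyl]benzene (Ar2–Br)
Conditions: Et3SiH, CF3CO2H, CH2Cl2, 0 °C
Reagents that add atoms: none
Why: Ionic hydrogenation; the diarylmethyl cation is stabilised by one ortho- and one para-benzyloxy group and should be captured by the silane faster than by any arene, while benzyl ethers and the aryl bromide are stable to brief exposure to CF3CO2H.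

Step 4
Reactants: 6 Ar2–Br; 2 4-(benzyloxy)-3-bromobenzaldehyde
Product: 8 (Ar2)[4-(benzyloxy)-3-bromophenyl]methanol (racemic), via aryllithium 7 (not isolated)
Conditions: n-BuLi, THF, −78 °C; then 2, −78 °C; H2O
Reagents that add atoms: none
Why: Same bromine–lithium exchange and aldehyde addition as step 2; exchange at −78 °C should outrun deprotonation of the diarylmethane CH2.

Step 5
Reactants: 8 (Ar2)[4-(benzyloxy)-3-bromophenyl]methanol
Product: 9 1-(benzyloxy)-2-bromo-4-{2-(benzyloxy)-5-[2-(benzyloxy)benzyl]benzyl}benzene (Ar3–Br)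
Conditions: Et3SiH, CF3CO2H, CH2Cl2, 0 °C
Reagents that add atoms: none
Why: Ionic hydrogenation as in step 3, with the silane in excess so that hydride capture outcompetes Friedel–Crafts alkylation of the free para position of ring G.

Step 6
Reactants: 9 Ar3–Br; 2 4-(benzyloxy)-3-bromobenzaldehyde
Product: 11 (Ar3)[4-(benzyloxy)-3-bromophenyl]methanol (racemic), via aryllithium 10 (not isolated)
Conditions: n-BuLi, THF, −78 °C; then 2, −78 °C; H2O
Reagents that add atoms: none
Why: Third round of bromine–lithium exchange and aryllithium addition to the same aldehyde building block.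

Step 7
Reactants: 11 (Ar3)[4-(benzyloxy)-3-bromophenyl]methanol
Product: 12 1-(benzyloxy)-2-bromo-4-{2-(benzyloxy)-5-[2-(benzyloxy)-5-(2-(benzyloxy)benzyl)benzyl]benzyl}benzene (Ar4–Br)
Conditions: Et3SiH, CF3CO2H, CH2Cl2, 0 °C
Reagents that add atoms: none
Why: Ionic hydrogenation as in steps 3 and 5 completes the four-ring chain with the bromine on the ring D carbon that will carry the C6 methylene.

Step 8
Reactants: 12 Ar4–Br
Product: 13 ethyl 3-(Ar4)propanoate
Conditions: BrZnCH2CH2CO2Et, Pd(OAc)2 (cat.), 2-dicyclohexylphosphino-2′,6′-dimethoxybiphenyl (SPhos, cat.), THF, 50 °C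
Reagents that add atoms: (3-ethoxy-3-oxopropyl)zinc bromide, CCOC(=O)CC[Zn]Br
Why: Negishi coupling; the electron-rich bulky phosphine on zerovalent palladium should allow oxidative addition into the ortho-alkoxy aryl bromide, and the primary alkylzinc homoenolate transmetalates without touching ester or benzyl ethers.

Step 9
Reactants: 13 ethyl 3-(Ar4)propanoate
Product: 14 N-methoxy-N-methyl-3-(Ar4)propanamide
Conditions: MeNH(OMe)·HCl, i-PrMgCl, THF, −20 to 0 °C; aq NH4Cl
Reagents that add atoms: N,O-dimethylhydroxylamine hydrochloride, CNOC.Cl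
Why: Direct ester-to-Weinreb-amide conversion through the magnesium amide of N,O-dimethylhydroxylamine, a standard aminolysis that the benzyl ethers tolerate.

Step 10
Reactants: 14 N-methoxy-N-methyl-3-(Ar4)propanamide; 15 ethyl vinyl ether
Product: 17 2-ethoxy-5-(Ar4)pent-1-en-3-one, via 1-ethoxyvinyllithium 16 (not isolated)
Conditions: 15, t-BuLi, THF, −78 to 0 °C; then 14, −78 °C; H2O
Reagents that add atoms: none
Why: α-Lithiation of the vinyl ether and acylation by the Weinreb amide, whose chelated tetrahedral adduct prevents over-addition; a non-acidic work-up protects the enol ether.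

Step 11
Reactants: 17 2-ethoxy-5-(Ar4)pent-1-en-3-one
Product: 19 4-diazo-2-ethoxy-5-(Ar4)pent-1-en-3-one, via trifluoroacetyl diketone 18 (not isolated)
Conditions: LiN(SiMe3)2, THF, −78 °C; CF3CO2CH2CF3; pH 5 phosphate work-up; then MsN3, Et3N, H2O, MeCN, rt
Reagents that add atoms: methanesulfonyl azide, CS(=O)(=O)N=[N+]=[N-]; 2,2,2-trifluoroethyl trifluoroacetate, O=C(OCC(F)(F)F)C(F)(F)F (its acyl group is held only in 18)
Why: Detrifluoroacetylative diazo transfer; 17 has a single enolisable CH2, the trifluoroacetyl group activates it for azide attack and is expelled as the N-acyl sulfonamide, and the method is designed for base-sensitive enones.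

Step 12
Reactants: 20 methyl 2-(2-hydroxyphenyl)acetate
Product: 21 methyl 2-[2-(benzyloxy)phenyl]acetate
Conditions: BnBr, K2CO3, acetone, reflux
Reagents that add atoms: benzyl bromide, BrCc1ccccc1
Why: Williamson etherification of the phenol; carbonate is too weak to alkylate the ester α-position.

Step 13
Reactants: 21 methyl 2-[2-(benzyloxy)phenyl]acetate
Product: 23 triisopropyl{3-[2-(benzyloxy)phenyl]prop-1-yn-1-yloxy}silane, via lithium ynolate 22 (not isolated)
Conditions: CH2Br2, lithium 2,2,6,6-tetramethylpiperidide, THF, −78 °C; 21; LiN(SiMe3)2; n-BuLi, −78 °C to rt; then i-Pr3SiCl, −78 °C to rt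
Reagents that add atoms: dibromomethane, BrCBr; chlorotriisopropylsilane, CC(C)[Si](Cl)(C(C)C)C(C)C
Why: Kowalski ester homologation stopped at the ynolate: dibromomethyllithium adds to the ester, base gives the dibromo ketone enolate, bromine–lithium exchange triggers a 1,2-shift of the arylmethyl group to ynolate 22, and the bulky silyl chloride reacts at oxygen.

Step 14
Reactants: 19 4-diazo-2-ethoxy-5-(Ar4)pent-1-en-3-one; 23 triisopropyl{3-[2-(benzyloxy)phenyl]prop-1-yn-1-yloxy}silane
Product: 27 4-(Ar4-methyl)-2-[2-(benzyloxy)benzyl]-5-ethoxy-3-(triisopropylsilyloxy)phenol, via vinylketene 24 (not isolated), via vinylcyclobutenone 25 (not isolated), via dienylketene 26 (not isolated)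
Conditions: 23 (1.5 equiv), hν (365 nm), degassed ClCH2CH2Cl, rt; then 80 °C
Reagents that add atoms: none
Why: Proposed new method: excitation of the diazo ketone chromophore of 19 expels N2 and the 1-ethoxyvinyl group migrates from the carbonyl carbon to the diazo carbon (Wolff rearrangement), giving vinylketene 24. The electron-rich siloxyalkyne 23 then adds across the ketene C=C bond in a [2+2] cycloaddition in which its oxygen-free carbon bonds to the ketene carbonyl carbon (C8a–C8) and its siloxy carbon to the ketene α-carbon (C7–C6), giving 4-vinylcyclobutenone 25. Strain drives conrotatory 4-electron opening of 25 to dienylketene 26, and a thermal disrotatory 6-electron electrocyclisation joins the ketene carbon to the vinyl CH2 (C8a–C4a), closing ring A as a cyclohexadienone that tautomerises to phenol 27. The closest known reaction type is the photochemical Wolff variant of the vinylketene–alkyne benzannulation with siloxyalkynes, which gives resorcinol monosilyl ethers; a 1-alkoxyvinyl migrating group leading to a phloroglucinol pattern has not been demonstrated. The extension is reasonable because the ethoxy group sits on the one vinyl carbon that forms no new bond and is only cross-conjugated with the ketene, so it should not quench the electrophilicity of the ketene carbonyl carbon. The selectivity the step needs is the regiochemistry of the ketene–alkyne union, and it is secured by the polarisation of 23, whose carbon remote from oxygen is the nucleophilic terminus. No stereocentre is formed: the quaternary carbon of 25 is planarised on ring opening, and the isomer of 26 with the wrong C=C geometry can revert to 25, so both should funnel to 27. Irradiation at 365 nm is chosen because only the diazo ketone absorbs there, which spares the aryl benzyl ethers.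

Step 15
Reactants: 27 4-(Ar4-methyl)-2-[2-(benzyloxy)benzyl]-5-ethoxy-3-(triisopropylsilyloxy)phenol; 28 ethyl (R)-3-hydroxy-3-phenylpropanoate
Product: 29 ethyl (S)-3-{4-(Ar4-methyl)-2-[2-(benzyloxy)benzyl]-5-ethoxy-3-(triisopropylsilyloxy)phenoxy}-3-phenylpropanoate
Conditions: PPh3, DIAD, toluene, 0 °C to rt
Reagents that add atoms: none
Why: Mitsunobu etherification; the only free phenol of 27 displaces the activated benzylic alcohol in an SN2 process, so the (R)-carbinol is inverted to the (S)-aryl ether that becomes C2.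

Step 16
Reactants: 29 ethyl (S)-3-aryloxy-3-phenylpropanoate
Product: 30 (S)-3-{4-(Ar4-methyl)-2-[2-(benzyloxy)benzyl]-5-ethoxy-3-(triisopropylsilyloxy)phenoxy}-3-phenylpropanoic acid
Conditions: Me3SnOH, ClCH2CH2Cl, 80 °C; then 5% aq HCl wash
Reagents that add atoms: trimethyltin hydroxide, C[Sn](C)(C)O
Why: Tin-hydroxide-mediated ester cleavage, chosen over alkali hydroxide because it is essentially non-basic and should avoid E1cB loss of the β-aryloxy group; aryl silyl and benzyl ethers are unaffected.

Step 17
Reactants: 30 (S)-3-aryloxy-3-phenylpropanoic acid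
Product: 32 (S)-6-(Ar4-methyl)-8-[2-(benzyloxy)benzyl]-5-ethoxy-2-phenyl-7-(triisopropylsilyloxy)chroman-4-one, via mixed anhydride 31 (not isolated)
Conditions: (CF3CO)2O, CH2Cl2, 0 °C to rt
Reagents that add atoms: trifluoroacetic anhydride, O=C(OC(=O)C(F)(F)F)C(F)(F)F (its atoms are held only in 31)
Why: Intramolecular Friedel–Crafts acylation through the mixed anhydride; C4a is the only free position of ring A and is activated by two ortho oxygens and one para oxygen, the ring formed is six-membered, and C2 takes no part, so its configuration is retained.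

Step 18
Reactants: 32 (S)-7-silyloxy flavanone
Product: 33 (S)-6-(Ar4-methyl)-8-[2-(benzyloxy)benzyl]-5-ethoxy-7-hydroxy-2-phenylchroman-4-one
Conditions: Bu4NF, AcOH, THF, 0 °C
Reagents that add atoms: none
Why: Fluoride cleavage of the aryl silyl ether, buffered with acetic acid so that no free phenoxide or basic fluoride can open ring C by retro-oxa-Michael reaction and racemise C2.

Step 19
Reactants: 33 (S)-5-ethoxy-7-hydroxy penta-O-benzyl flavanone
Product: 34 sarmentosumin C
Conditions: BCl3, C6HMe5, CH2Cl2, −78 to 0 °C; MeOH/H2O quench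
Reagents that add atoms: none
Why: Lewis-acid dealkylation; BCl3 cleaves the five aryl benzyl ethers at low temperature with pentamethylbenzene trapping the benzyl cations, and chelation of boron between the C4 carbonyl and the peri oxygen should activate the C5 ethyl ether for chloride attack.

**Compound list**

1 | 3-bromo-4-hydroxybenzaldehyde | O=Cc1ccc(O)c(Br)c1 | starting material
2 | 4-(benzyloxy)-3-bromobenzaldehyde | O=Cc1ccc(OCc2ccccc2)c(Br)c1 | intermediate
3 | 1-(benzyloxy)-2-bromobenzene | Brc1ccccc1OCc1ccccc1 | starting material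
4 | [2-(benzyloxy)phenyl]lithium | [Li]c1ccccc1OCc1ccccc1 | intermediate
5 | [2-(benzyloxy)phenyl][4-(benzyloxy)-3-bromophenyl]methanol (racemic) | OC(c1ccccc1OCc1ccccc1)c1ccc(OCc2ccccc2)c(Br)c1 | intermediate
6 | 1-(benzyloxy)-2-bromo-4-[2-(benzyloxy)benzyl]benzene (Ar2–Br) | Brc1cc(Cc2ccccc2OCc2ccccc2)ccc1OCc1ccccc1 | intermediate
7 | Ar2–Li | [Li]c1cc(Cc2ccccc2OCc2ccccc2)ccc1OCc1ccccc1 | intermediate
8 | (Ar2)[4-(benzyloxy)-3-bromophenyl]methanol (racemic) | OC(c1ccc(OCc2ccccc2)c(Br)c1)c1cc(Cc2ccccc2OCc2ccccc2)ccc1OCc1ccccc1 | intermediate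
9 | Ar3–Br | Brc1cc(Cc2cc(Cc3ccccc3OCc3ccccc3)ccc2OCc2ccccc2)ccc1OCc1ccccc1 | intermediate
10 | Ar3–Li | [Li]c1cc(Cc2cc(Cc3ccccc3OCc3ccccc3)ccc2OCc2ccccc2)ccc1OCc1ccccc1 | intermediate
11 | (Ar3)[4-(benzyloxy)-3-bromophenyl]methanol (racemic) | OC(c1ccc(OCc2ccccc2)c(Br)c1)c1cc(Cc2cc(Cc3ccccc3OCc3ccccc3)ccc2OCc2ccccc2)ccc1OCc1ccccc1 | intermediate
12 | Ar4–Br | Brc1cc(Cc2cc(Cc3cc(Cc4ccccc4OCc4ccccc4)ccc3OCc3ccccc3)ccc2OCc2ccccc2)ccc1OCc1ccccc1 | intermediate
13 | ethyl 3-(Ar4)propanoate | CCOC(=O)CCc1cc(Cc2cc(Cc3cc(Cc4ccccc4OCc4ccccc4)ccc3OCc3ccccc3)ccc2OCc2ccccc2)ccc1OCc1ccccc1 | intermediate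
14 | N-methoxy-N-methyl-3-(Ar4)propanamide | CON(C)C(=O)CCc1cc(Cc2cc(Cc3cc(Cc4ccccc4OCc4ccccc4)ccc3OCc3ccccc3)ccc2OCc2ccccc2)ccc1OCc1ccccc1 | intermediate
15 | ethyl vinyl ether | C=COCC | starting material
16 | 1-ethoxyvinyllithium | [Li]C(=C)OCC | intermediate
17 | 2-ethoxy-5-(Ar4)pent-1-en-3-one | C=C(OCC)C(=O)CCc1cc(Cc2cc(Cc3cc(Cc4ccccc4OCc4ccccc4)ccc3OCc3ccccc3)ccc2OCc2ccccc2)ccc1OCc1ccccc1 | intermediate
18 | 5-ethoxy-1,1,1-trifluoro-3-(Ar4-methyl)hex-5-ene-2,4-dione | C=C(OCC)C(=O)C(C(=O)C(F)(F)F)Cc1cc(Cc2cc(Cc3cc(Cc4ccccc4OCc4ccccc4)ccc3OCc3ccccc3)ccc2OCc2ccccc2)ccc1OCc1ccccc1 | intermediate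
19 | 4-diazo-2-ethoxy-5-(Ar4)pent-1-en-3-one | C=C(OCC)C(=O)C(=[N+]=[N-])Cc1cc(Cc2cc(Cc3cc(Cc4ccccc4OCc4ccccc4)ccc3OCc3ccccc3)ccc2OCc2ccccc2)ccc1OCc1ccccc1 | intermediate
20 | methyl 2-(2-hydroxyphenyl)acetate | COC(=O)Cc1ccccc1O | starting material
21 | methyl 2-[2-(benzyloxy)phenyl]acetate | COC(=O)Cc1ccccc1OCc1ccccc1 | intermediate
22 | lithium 3-[2-(benzyloxy)phenyl]prop-1-yn-1-olate | [Li]OC#CCc1ccccc1OCc1ccccc1 | intermediate
23 | triisopropyl{3-[2-(benzyloxy)phenyl]prop-1-yn-1-yloxy}silane | CC(C)[Si](OC#CCc1ccccc1OCc1ccccc1)(C(C)C)C(C)C | intermediate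
24 | 2-(Ar4-methyl)-3-ethoxybuta-1,3-dien-1-one (vinylketene) | O=C=C(C(=C)OCC)Cc1cc(Cc2cc(Cc3cc(Cc4ccccc4OCc4ccccc4)ccc3OCc3ccccc3)ccc2OCc2ccccc2)ccc1OCc1ccccc1 | intermediate
25 | 4-(Ar4-methyl)-2-[2-(benzyloxy)benzyl]-4-(1-ethoxyvinyl)-3-(triisopropylsilyloxy)cyclobut-2-en-1-one (racemic) | O=C1C(Cc2ccccc2OCc2ccccc2)=C(O[Si](C(C)C)(C(C)C)C(C)C)C1(C(=C)OCC)Cc1cc(Cc2cc(Cc3cc(Cc4ccccc4OCc4ccccc4)ccc3OCc3ccccc3)ccc2OCc2ccccc2)ccc1OCc1ccccc1 | intermediate
26 | 4-(Ar4-methyl)-2-[2-(benzyloxy)benzyl]-5-ethoxy-3-(triisopropylsilyloxy)hexa-1,3,5-trien-1-one (ketene and ethoxyvinyl cis on the central C=C) | O=C=C(Cc1ccccc1OCc1ccccc1)/C(O[Si](C(C)C)(C(C)C)C(C)C)=C(/Cc1cc(Cc2cc(Cc3cc(Cc4ccccc4OCc4ccccc4)ccc3OCc3ccccc3)ccc2OCc2ccccc2)ccc1OCc1ccccc1)C(=C)OCC | intermediate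
27 | 4-(Ar4-methyl)-2-[2-(benzyloxy)benzyl]-5-ethoxy-3-(triisopropylsilyloxy)phenol | CCOc1cc(O)c(Cc2ccccc2OCc2ccccc2)c(O[Si](C(C)C)(C(C)C)C(C)C)c1Cc1cc(Cc2cc(Cc3cc(Cc4ccccc4OCc4ccccc4)ccc3OCc3ccccc3)ccc2OCc2ccccc2)ccc1OCc1ccccc1 | intermediate
28 | ethyl (R)-3-hydroxy-3-phenylpropanoate | CCOC(=O)C[C@@H](O)c1ccccc1 | starting material
29 | ethyl (S)-3-{4-(Ar4-methyl)-2-[2-(benzyloxy)benzyl]-5-ethoxy-3-(triisopropylsilyloxy)phenoxy}-3-phenylpropanoate | CCOC(=O)C[C@@H](c1ccccc1)Oc1cc(OCC)c(Cc2cc(Cc3cc(Cc4cc(Cc5ccccc5OCc5ccccc5)ccc4OCc4ccccc4)ccc3OCc3ccccc3)ccc2OCc2ccccc2)c(O[Si](C(C)C)(C(C)C)C(C)C)c1Cc1ccccc1OCc1ccccc1 | intermediate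
30 | (S)-3-{4-(Ar4-methyl)-2-[2-(benzyloxy)benzyl]-5-ethoxy-3-(triisopropylsilyloxy)phenoxy}-3-phenylpropanoic acid | OC(=O)C[C@@H](c1ccccc1)Oc1cc(OCC)c(Cc2cc(Cc3cc(Cc4cc(Cc5ccccc5OCc5ccccc5)ccc4OCc4ccccc4)ccc3OCc3ccccc3)ccc2OCc2ccccc2)c(O[Si](C(C)C)(C(C)C)C(C)C)c1Cc1ccccc1OCc1ccccc1 | intermediate
31 | mixed anhydride of 30 with trifluoroacetic acid | O=C(OC(=O)C(F)(F)F)C[C@@H](c1ccccc1)Oc1cc(OCC)c(Cc2cc(Cc3cc(Cc4cc(Cc5ccccc5OCc5ccccc5)ccc4OCc4ccccc4)ccc3OCc3ccccc3)ccc2OCc2ccccc2)c(O[Si](C(C)C)(C(C)C)C(C)C)c1Cc1ccccc1OCc1ccccc1 | intermediate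
32 | (S)-6-(Ar4-methyl)-8-[2-(benzyloxy)benzyl]-5-ethoxy-2-phenyl-7-(triisopropylsilyloxy)chroman-4-one | O=C1C[C@@H](c2ccccc2)Oc2c(Cc3ccccc3OCc3ccccc3)c(O[Si](C(C)C)(C(C)C)C(C)C)c(Cc3cc(Cc4cc(Cc5cc(Cc6ccccc6OCc6ccccc6)ccc5OCc5ccccc5)ccc4OCc4ccccc4)ccc3OCc3ccccc3)c(OCC)c21 | intermediate
33 | (S)-6-(Ar4-methyl)-8-[2-(benzyloxy)benzyl]-5-ethoxy-7-hydroxy-2-phenylchroman-4-one | O=C1C[C@@H](c2ccccc2)Oc2c(Cc3ccccc3OCc3ccccc3)c(O)c(Cc3cc(Cc4cc(Cc5cc(Cc6ccccc6OCc6ccccc6)ccc5OCc5ccccc5)ccc4OCc4ccccc4)ccc3OCc3ccccc3)c(OCC)c21 | intermediate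
34 | sarmentosumin C | O=C1C[C@@H](c2ccccc2)Oc2c(Cc3ccccc3O)c(O)c(Cc3cc(Cc4cc(Cc5cc(Cc6ccccc6O)ccc5O)ccc4O)ccc3O)c(O)c21 | target

**Step count and least certain steps**

Total: 19 steps. Longest linear sequence: 17 steps (steps 1 to 11, then 14 to 19); steps 12 and 13 form the short branch.

Step 14 (key step, new method). Three processes are most likely to defeat it:
- a 1,2-hydrogen shift from the benzylic CH2 next to the carbene carbon competing with vinyl migration, because that CH2 is activated by ring D;
- 4-electron closure or dimerisation of the alkoxyvinylketene before the alkyne intercepts it, the closed form being a vinylogous ester that reopens only sluggishly;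
- competing light absorption and photocleavage by the aryl benzyl ethers if a shorter wavelength turns out to be needed.

Fallback with known chemistry, setting out from bromide 12 and coming back at 33, with ring A taken from purchased phloroglucinol instead of being built. Acid-catalysed mono-ethylation (EtOH, HCl) gives 5-ethoxybenzene-1,3-diol F1, and MOMCl/i-Pr2NEt converts it into 1-ethoxy-3,5-bis(methoxymethoxy)benzene F2, the substrate for metalation. Directed ortho-lithiation (n-BuLi, THF, 0 °C) between the two methoxymethoxy groups and alkylation with 1-(benzyloxy)-2-(bromomethyl)benzene (CuI cat.) places the ring H benzyl on the future C8 and gives 2-[2-(benzyloxy)benzyl]-5-ethoxy-1,3-bis(methoxymethoxy)benzene F3, which has a mirror plane, so its two free ring positions are equivalent. Monobromination with NBS gives 2-[2-(benzyloxy)benzyl]-4-bromo-5-ethoxy-1,3-bis(methoxymethoxy)benzene F4, and bromine–lithium exchange followed by DMF gives 3-[2-(benzyloxy)benzyl]-6-ethoxy-2,4-bis(methoxymethoxy)benzaldehyde F5, the electrophile for the chain. The aryllithium Ar4–Li F6, made from 12 with n-BuLi at −78 °C, adds to F5 to give {3-[2-(benzyloxy)benzyl]-6-ethoxy-2,4-bis(methoxymethoxy)phenyl}(Ar4)methanol F7, a racemic carbinol. Et3SiH/CF3CO2H followed by HCl/MeOH reduces the carbinol and removes both methoxymethyl groups to give 4-(Ar4-methyl)-2-[2-(benzyloxy)benzyl]-5-ethoxybenzene-1,3-diol F8, which is 27 without its silyl group. Mitsunobu reaction with 28 should take place at the C8a hydroxyl, which has one ortho substituent, in preference to the C7 hydroxyl, which has two, giving ethyl (S)-3-{4-(Ar4-methyl)-2-[2-(benzyloxy)benzyl]-5-ethoxy-3-hydroxyphenoxy}-3-phenylpropanoate F9, and Me3SnOH then gives (S)-3-{4-(Ar4-methyl)-2-[2-(benzyloxy)benzyl]-5-ethoxy-3-hydroxyphenoxy}-3-phenylpropanoic acid F10, which the conditions of step 17 close to 33. The price is site control in two places (lithiation of F2, Mitsunobu of F8) and a longer sequence.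

Step 13. The arylacetate α-protons are acidic, so deprotonation of 21 by dibromomethyllithium or the amide base may compete with carbonyl addition and lead to Claisen self-condensation instead of the ynolate. Fallback from 21, coming back at 23: i-Bu2AlH at −78 °C gives 2-[2-(benzyloxy)phenyl]acetaldehyde F11, and Ohira–Bestmann homologation (dimethyl 1-diazo-2-oxopropylphosphonate, K2CO3, MeOH) gives 1-(benzyloxy)-2-(prop-2-yn-1-yl)benzene F12, a terminal alkyne. Its lithium acetylide (n-BuLi, −78 °C) is oxidised with LiOOt-Bu to the same ynolate 22, which is silylated with i-Pr3SiOTf to 23. This replaces the carbenoid rearrangement by oxidation of an acetylide.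

Step 15. The activated carbinol lies next to an ester-acidified CH2, so elimination to the cinnamate may compete with substitution, and partial ionisation at the benzylic centre would erode the inversion. Fallback from 27, coming back at 30: Mitsunobu reaction with purchased (R)-1-phenylbut-3-en-1-ol, which has no acidifying group, gives 4-(Ar4-methyl)-2-[2-(benzyloxy)benzyl]-5-ethoxy-1-[(S)-1-phenylbut-3-enyloxy]-3-(triisopropylsilyloxy)benzene F13, the homoallyl aryl ether. Lemieux–Johnson cleavage (OsO4 cat., NaIO4, 2,6-lutidine) gives (S)-3-{4-(Ar4-methyl)-2-[2-(benzyloxy)benzyl]-5-ethoxy-3-(triisopropylsilyloxy)phenoxy}-3-phenylpropanal F14, and Pinnick oxidation (NaClO2, NaH2PO4, 2-methyl-2-butene) gives acid 30 directly, so step 16 is not needed. The carboxyl group is thus unmasked only after the ether bond is in place.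

Step 19. Benzyl cations may re-alkylate the electron-rich phenol rings despite the scavenger, the ethyl group may leave more slowly than a methyl group would, and prolonged Lewis-acid exposure may open ring C and erode the configuration at C2. Fallback from 33, coming back at 34: hydrogenolysis (H2, Pd/C, EtOAc/MeOH) removes the five benzyl groups without generating cations and gives 5-O-ethyl sarmentosumin C F15, in which only the chelated peri ethyl ether remains. BCl3 in CH2Cl2 then has this single ether to cleave and can be applied with more time and at 0 °C without benzylation side reactions.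

**Further compounds**

F1 | step 14 | 5-ethoxybenzene-1,3-diol | CCOc1cc(O)cc(O)c1
F2 | step 14 | 1-ethoxy-3,5-bis(methoxymethoxy)benzene | CCOc1cc(OCOC)cc(OCOC)c1
F3 | step 14 | 2-[2-(benzyloxy)benzyl]-5-ethoxy-1,3-bis(methoxymethoxy)benzene | CCOc1cc(OCOC)c(Cc2ccccc2OCc2ccccc2)c(OCOC)c1
F4 | step 14 | 2-[2-(benzyloxy)benzyl]-4-bromo-5-ethoxy-1,3-bis(methoxymethoxy)benzene | CCOc1cc(OCOC)c(Cc2ccccc2OCc2ccccc2)c(OCOC)c1Br
F5 | step 14 | 3-[2-(benzyloxy)benzyl]-6-ethoxy-2,4-bis(methoxymethoxy)benzaldehyde | CCOc1cc(OCOC)c(Cc2ccccc2OCc2ccccc2)c(OCOC)c1C=O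
F6 | step 14 | Ar4–Li | [Li]c1cc(Cc2cc(Cc3cc(Cc4ccccc4OCc4ccccc4)ccc3OCc3ccccc3)ccc2OCc2ccccc2)ccc1OCc1ccccc1
F7 | step 14 | {3-[2-(benzyloxy)benzyl]-6-ethoxy-2,4-bis(methoxymethoxy)phenyl}(Ar4)methanol (racemic) | CCOc1cc(OCOC)c(Cc2ccccc2OCc2ccccc2)c(OCOC)c1C(O)c1cc(Cc2cc(Cc3cc(Cc4ccccc4OCc4ccccc4)ccc3OCc3ccccc3)ccc2OCc2ccccc2)ccc1OCc1ccccc1
F8 | step 14 | 4-(Ar4-methyl)-2-[2-(benzyloxy)benzyl]-5-ethoxybenzene-1,3-diol | CCOc1cc(O)c(Cc2ccccc2OCc2ccccc2)c(O)c1Cc1cc(Cc2cc(Cc3cc(Cc4ccccc4OCc4ccccc4)ccc3OCc3ccccc3)ccc2OCc2ccccc2)ccc1OCc1ccccc1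
F9 | step 14 | ethyl (S)-3-{4-(Ar4-methyl)-2-[2-(benzyloxy)benzyl]-5-ethoxy-3-hydroxyphenoxy}-3-phenylpropanoate | CCOC(=O)C[C@@H](c1ccccc1)Oc1cc(OCC)c(Cc2cc(Cc3cc(Cc4cc(Cc5ccccc5OCc5ccccc5)ccc4OCc4ccccc4)ccc3OCc3ccccc3)ccc2OCc2ccccc2)c(O)c1Cc1ccccc1OCc1ccccc1
F10 | step 14 | (S)-3-{4-(Ar4-methyl)-2-[2-(benzyloxy)benzyl]-5-ethoxy-3-hydroxyphenoxy}-3-phenylpropanoic acid | OC(=O)C[C@@H](c1ccccc1)Oc1cc(OCC)c(Cc2cc(Cc3cc(Cc4cc(Cc5ccccc5OCc5ccccc5)ccc4OCc4ccccc4)ccc3OCc3ccccc3)ccc2OCc2ccccc2)c(O)c1Cc1ccccc1OCc1ccccc1
F11 | step 13 | 2-[2-(benzyloxy)phenyl]acetaldehyde | O=CCc1ccccc1OCc1ccccc1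
F12 | step 13 | 1-(benzyloxy)-2-(prop-2-yn-1-yl)benzene | C#CCc1ccccc1OCc1ccccc1
F13 | step 15 | 4-(Ar4-methyl)-2-[2-(benzyloxy)benzyl]-5-ethoxy-1-[(S)-1-phenylbut-3-enyloxy]-3-(triisopropylsilyloxy)benzene | C=CC[C@@H](c1ccccc1)Oc1cc(OCC)c(Cc2cc(Cc3cc(Cc4cc(Cc5ccccc5OCc5ccccc5)ccc4OCc4ccccc4)ccc3OCc3ccccc3)ccc2OCc2ccccc2)c(O[Si](C(C)C)(C(C)C)C(C)C)c1Cc1ccccc1OCc1ccccc1
F14 | step 15 | (S)-3-{4-(Ar4-methyl)-2-[2-(benzyloxy)benzyl]-5-ethoxy-3-(triisopropylsilyloxy)phenoxy}-3-phenylpropanal | O=CC[C@@H](c1ccccc1)Oc1cc(OCC)c(Cc2cc(Cc3cc(Cc4cc(Cc5ccccc5OCc5ccccc5)ccc4OCc4ccccc4)ccc3OCc3ccccc3)ccc2OCc2ccccc2)c(O[Si](C(C)C)(C(C)C)C(C)C)c1Cc1ccccc1OCc1ccccc1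
F15 | step 19 | 5-O-ethyl sarmentosumin C | O=C1C[C@@H](c2ccccc2)Oc2c(Cc3ccccc3O)c(O)c(Cc3cc(Cc4cc(Cc5cc(Cc6ccccc6O)ccc5O)ccc4O)ccc3O)c(OCC)c21
A1 | alternative 1 | penta-MOM flavone dialdehyde (formyl groups on C8 and on ring F) | O=C1C=C(c2ccccc2)Oc2c(C=O)c(OCOC)c(Cc3cc(Cc4cc(Cc5cc(C=O)ccc5OCOC)ccc4OCOC)ccc3OCOC)c(OCOC)c21
A2 | alternative 1 | cyclohex-2-enone | O=C1C=CCCC1
A3 | alternative 1 | penta-MOM flavone with both terminal 2-hydroxyphenyl rings | O=C1C=C(c2ccccc2)Oc2c(Cc3ccccc3O)c(OCOC)c(Cc3cc(Cc4cc(Cc5cc(Cc6ccccc6O)ccc5OCOC)ccc4OCOC)ccc3OCOC)c(OCOC)c21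
A4 | alternative 2 | hepta-MOM (S)-bromo carbinol (C8a bromide, C4 silyl ether as epimer mixture) | CC(C)(C)[Si](C)(C)OC(C[C@H](O)c1ccccc1)c1c(Br)c(Cc2ccccc2OCOC)c(OCOC)c(Cc2cc(Cc3cc(Cc4cc(Cc5ccccc5OCOC)ccc4OCOC)ccc3OCOC)ccc2OCOC)c1OCOC
A5 | alternative 2 | hepta-MOM (2S)-4-silyloxyflavan (C4 epimer mixture) | CC(C)(C)[Si](C)(C)OC1C[C@@H](c2ccccc2)Oc2c(Cc3ccccc3OCOC)c(OCOC)c(Cc3cc(Cc4cc(Cc5cc(Cc6ccccc6OCOC)ccc5OCOC)ccc4OCOC)ccc3OCOC)c(OCOC)c21
A6 | alternative 3 | hepta-benzyl (S)-3-aryloxy-3-phenylpropanoic acid | OC(=O)C[C@@H](c1ccccc1)Oc1cc(OCc2ccccc2)c(Cc2cc(Cc3cc(Cc4cc(Cc5ccccc5OCc5ccccc5)ccc4OCc4ccccc4)ccc3OCc3ccccc3)ccc2OCc2ccccc2)c(OCc2ccccc2)c1Cc1ccccc1OCc1ccccc1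
A7 | alternative 3 | (S)-hepta-O-benzyl sarmentosumin C | O=C1C[C@@H](c2ccccc2)Oc2c(Cc3ccccc3OCc3ccccc3)c(OCc3ccccc3)c(Cc3cc(Cc4cc(Cc5cc(Cc6ccccc6OCc6ccccc6)ccc5OCc5ccccc5)ccc4OCc4ccccc4)ccc3OCc3ccccc3)c(OCc3ccccc3)c21
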